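**Retrosynthetic overview**
1. The target comes from its 4-oxo derivative (a chroman-4-one). The C4 carbonyl is removed last, with hydride reagents only, so the terminal alkene is not touched.
2. Key disconnection: O1–C2 of the oxygen ring, closed by an enantioselective intramolecular oxa-Michael addition. This leads back to an open aryl enone, made from 2-acetyl-3,5,6-trimethylhydroquinone and the C18 methyl ketone (6R,10S)-6,10,14-trimethylpentadec-14-en-2-one.
3. The ketone comes from an acetyl donor and a C16 alkyl chloride. The chloride comes from a C6'–C7' sp3–sp3 coupling of a C9 bromide (C8' centre, alkene) with a C7 bromo chloride (C4' centre).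
4. The C9 bromide comes from 4-bromo-2-methylbut-1-ene and (S)-3-bromo-2-methylpropan-1-ol. The C7 piece comes from (S)-citronellyl bromide by ozonolysis.
5. Ring order: the arene (ring A) is bought. The oxygen ring (ring B) is the only ring made, and it is made in the key step.

Assumption: C8' is labelled S in the target only because the 12'-ene raises the priority of the tail branch (the spatial arrangement is that of natural 4'R,8'R-α-tocopherol), and the acid enantiomer of step 8 is taken to be the one that gives 2R; a model run shows which that is.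

Primed locants count the side chain from C1', the carbon bonded to C2.

**Step 1**
Reactants: 1 4-bromo-2-methylbut-1-ene; 2 (S)-3-bromo-2-methylpropan-1-ol
Product: 4 (R)-2,6-dimethylhept-6-en-1-ol, via 3-methylbut-3-enylmagnesium bromide 3 (not isolated)
Conditions: 1 (2.3 equiv), Mg, THF, rt; then 2, Li2CuCl4 (3 mol %), THF, −78 °C → rt; aq NH4Cl
Reagents that add atoms: none
Why: Copper-catalysed sp3–sp3 Grignard cross-coupling (Kochi–Schlosser type): the first equivalent of 3 deprotonates 2, the second displaces its primary bromide, and the stereocentre of 2, one carbon from the reacting site, is carried over unchanged to become C8'.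

**Step 2**
Reactants: 4 (R)-2,6-dimethylhept-6-en-1-ol
Product: 5 (R)-7-bromo-2,6-dimethylhept-1-ene
Conditions: CBr4, PPh3, CH2Cl2, 0 °C
Reagents that add atoms: carbon tetrabromide BrC(Br)(Br)Br
Why: Appel reaction: SN2 bromination of the primary alcohol under neutral conditions that leave the 1,1-disubstituted alkene and the neighbouring stereocentre untouched.

**Step 3**
Reactants: 6 (S)-citronellyl bromide
Product: 8 (S)-6-bromo-4-methylhexan-1-ol, via (S)-6-bromo-4-methylhexanal 7 (not isolated)
Conditions: O3, CH2Cl2/MeOH, −78 °C; then NaBH4, −78 → 0 °C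
Reagents that add atoms: ozone [O-][O+]=O
Why: Ozonolysis with reductive work-up cleaves the only alkene to the aldehyde and on to the primary alcohol, the alkyl bromide survives, and the chiral-pool stereocentre of 6 becomes C4'.

**Step 4**
Reactants: 8 (S)-6-bromo-4-methylhexan-1-ol
Product: 9 (S)-1-bromo-6-chloro-3-methylhexane
Conditions: NCS, PPh3, THF, 0 °C → rt
Reagents that add atoms: N-chlorosuccinimide O=C1CCC(=O)N1Cl
Why: Appel-type chlorination gives a dihalide whose two ends differ enough in reactivity (C–Br over C–Cl) to be addressed one after the other, and no stereocentre is involved.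

**Step 5**
Reactants: 5 (R)-7-bromo-2,6-dimethylhept-1-ene; 9 (S)-1-bromo-6-chloro-3-methylhexane
Product: 11 (6S,10R)-13-chloro-2,6,10-trimethyltridec-1-ene, via (R)-2,6-dimethylhept-6-enylmagnesium bromide 10 (not isolated)
Conditions: 5, Mg, THF, 40 °C; then 9, Li2CuCl4 (5 mol %), THF, −30 °C → rt; aq NH4Cl
Reagents that add atoms: none
Why: Copper-catalysed sp3–sp3 Grignard cross-coupling forms C6'–C7' only at the C–Br bond of 9 because primary chlorides are inert under these conditions, and both stereocentres are remote from the reacting carbons.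

**Step 6**
Reactants: 11 (6S,10R)-13-chloro-2,6,10-trimethyltridec-1-ene
Product: 13 (6R,10S)-6,10,14-trimethylpentadec-14-en-2-one, via (4R,8S)-4,8,12-trimethyltridec-12-enylmagnesium chloride 12 (not isolated)
Conditions: Mg (I2-activated), THF, reflux; then MeC(O)N(OMe)Me, 0 °C; aq NH4Cl
Reagents that add atoms: N-methoxy-N-methylacetamide CC(=O)N(C)OC
Why: Weinreb ketone synthesis: the chelated tetrahedral adduct stops the Grignard addition at the methyl ketone, and the terminal alkene is inert to Mg and to the amide.

**Step 7**
Reactants: 14 2,3,5-trimethylhydroquinone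
Product: 15 1-(2,5-dihydroxy-3,4,6-trimethylphenyl)ethan-1-one
Conditions: AcOH, BF3·OEt2, 100 °C; then H2O
Reagents that add atoms: acetic acid CC(=O)O
Why: Friedel–Crafts (Nencki-type) C-acylation at the only free ring position, driven by formation of the chelated ortho-hydroxy ketone.

**Step 8 (key step)**
Reactants: 13 (6R,10S)-6,10,14-trimethylpentadec-14-en-2-one; 15 1-(2,5-dihydroxy-3,4,6-trimethylphenyl)ethan-1-one
Product: 17 (2R)-6-hydroxy-2,5,7,8-tetramethyl-2-[(4R,8S)-4,8,12-trimethyltridec-12-en-1-yl]chroman-4-one, via open-chain (E)-enone 16 (not isolated)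
Conditions: pyrrolidine (20 mol %), 3,3'-bis(2,4,6-triisopropylphenyl)-1,1'-binaphthalene-2,2'-diyl hydrogen phosphate (20 mol %, its enantiomer chosen for the 2R configuration), 4 Å MS, toluene, 35 °C, N2
Reagents that add atoms: none
Why: Proposed new method: an enantioselective Kabbe annulation in which the achiral acid co-catalyst of the known pyrrolidine-mediated chromanone synthesis is replaced by a bulky chiral phosphoric acid; pyrrolidine condenses 13 and 15 to the conjugated iminium/enone 16, whose E and Z forms interconvert through the dienamine; the phosphate ion-pairs with the iminium and hydrogen-bonds the ortho phenol O–H, so O1 adds to one face of C2 of the better-fitting E isomer (methyl in the pocket, long chain pointing out) and the O1–C2 bond closes ring B and sets 2R; the acid is far too weak to protonate the isolated 1,1-disubstituted alkene, and the product carbonyl, shielded by the peri methyl group, re-forms an iminium only slowly, which limits retro-oxa-Michael erosion; the closest known reaction types are the racemic Kabbe condensation, counteranion-directed iminium catalysis (which already distinguishes methyl from a linear alkyl group at the β-carbon of E/Z enal mixtures) and organocatalytic intramolecular oxa-Michael additions.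

**Step 9**
Reactants: 17 (2R)-6-hydroxy-2,5,7,8-tetramethyl-2-[(4R,8S)-4,8,12-trimethyltridec-12-en-1-yl]chroman-4-one
Product: 19 (2R)-2,5,7,8-tetramethyl-2-[(4R,8S)-4,8,12-trimethyltridec-12-en-1-yl]chroman-6-ol, via chromane-4,6-diol aluminium alkoxide 18 (not isolated)
Conditions: LiAlH4, AlCl3 (1:3), Et2O, 0 °C → rt; cold 1 M HCl
Reagents that add atoms: none
Why: Mixed-hydride (chloroalane) hydrogenolysis of an electron-rich aryl ketone: hydride gives the benzylic alkoxide 18, aluminium-assisted ionisation gives a cation stabilised by the ortho ring oxygen, a second hydride traps it, the hydridic proton-free medium cannot protonate the terminal alkene, and C2 takes no part.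

**Compound list**
1 | 4-bromo-2-methylbut-1-ene | C=C(C)CCBr | starting material
2 | (S)-3-bromo-2-methylpropan-1-ol | C[C@@H](CO)CBr | starting material
3 | 3-methylbut-3-enylmagnesium bromide (not isolated) | C=C(C)CC[Mg]Br | intermediate
4 | (R)-2,6-dimethylhept-6-en-1-ol | C=C(C)CCC[C@@H](C)CO | intermediate
5 | (R)-7-bromo-2,6-dimethylhept-1-ene | C=C(C)CCC[C@@H](C)CBr | intermediate
6 | (S)-citronellyl bromide = (S)-8-bromo-2,6-dimethyloct-2-ene | C[C@@H](CCC=C(C)C)CCBr | starting material
7 | (S)-6-bromo-4-methylhexanal (not isolated) | C[C@@H](CCC=O)CCBr | intermediate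
8 | (S)-6-bromo-4-methylhexan-1-ol | C[C@@H](CCCO)CCBr | intermediate
9 | (S)-1-bromo-6-chloro-3-methylhexane | C[C@@H](CCCCl)CCBr | intermediate
10 | (R)-2,6-dimethylhept-6-enylmagnesium bromide (not isolated) | C=C(C)CCC[C@@H](C)C[Mg]Br | intermediate
11 | (6S,10R)-13-chloro-2,6,10-trimethyltridec-1-ene | C=C(C)CCC[C@@H](C)CCC[C@@H](C)CCCCl | intermediate
12 | (4R,8S)-4,8,12-trimethyltridec-12-enylmagnesium chloride (not isolated) | C=C(C)CCC[C@@H](C)CCC[C@@H](C)CCC[Mg]Cl | intermediate
13 | (6R,10S)-6,10,14-trimethylpentadec-14-en-2-one | C=C(C)CCC[C@@H](C)CCC[C@@H](C)CCCC(C)=O | intermediate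
14 | 2,3,5-trimethylhydroquinone | Cc1cc(O)c(C)c(C)c1O | starting material
15 | 1-(2,5-dihydroxy-3,4,6-trimethylphenyl)ethan-1-one | CC(=O)c1c(C)c(O)c(C)c(C)c1O | intermediate
16 | (2E,7R,11S)-1-(2,5-dihydroxy-3,4,6-trimethylphenyl)-3,7,11,15-tetramethylhexadeca-2,15-dien-1-one (not isolated; E drawn, E/Z equilibrate) | C=C(C)CCC[C@@H](C)CCC[C@@H](C)CCC/C(C)=C/C(=O)c1c(C)c(O)c(C)c(C)c1O | intermediate
17 | (2R)-6-hydroxy-2,5,7,8-tetramethyl-2-[(4R,8S)-4,8,12-trimethyltridec-12-en-1-yl]chroman-4-one | C=C(C)CCC[C@@H](C)CCC[C@@H](C)CCC[C@]1(C)CC(=O)c2c(C)c(O)c(C)c(C)c2O1 | intermediate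
18 | (2R,4RS)-2,5,7,8-tetramethyl-2-[(4R,8S)-4,8,12-trimethyltridec-12-en-1-yl]chromane-4,6-diol (formed as its aluminium alkoxide, not isolated) | C=C(C)CCC[C@@H](C)CCC[C@@H](C)CCC[C@]1(C)CC(O)c2c(C)c(O)c(C)c(C)c2O1 | intermediate
19 | (2R)-2,5,7,8-tetramethyl-2-[(4R,8S)-4,8,12-trimethyltridec-12-en-1-yl]chroman-6-ol | C=C(C)CCC[C@@H](C)CCC[C@@H](C)CCC[C@]1(C)CCc2c(C)c(O)c(C)c(C)c2O1 | target

**Step count**
- Total steps: 9.
- Longest linear sequence: 6 (steps 1, 2, 5, 6, 8, 9). The branch 3, 4, 5, 6, 8, 9 is equally long.

**Steps most likely to fail**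

*Step 8 (the proposed new step).*
- Risks: low facial selectivity at C2, slow turnover of the pyrrolidinium phosphate, or erosion by retro-oxa-Michael reaction.
- The fallback sets out from 13 and 15 and uses only known chemistry.
- The classical Kabbe condensation (pyrrolidine, 1 equiv, toluene, reflux with water removal) gives the 1:1 C2-epimer mixture (2RS)-chromanone F1.
- Preparative HPLC on a cellulose tris(3,5-dimethylphenylcarbamate) phase separates F1 into 17 and the (2S)-chromanone F2.
- F2 is re-equilibrated to F1 with pyrrolidine (retro-oxa-Michael/oxa-Michael) and recycled.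
- The fallback comes back to the route at 17.

*Step 9.*
- Risks: the aluminium Lewis acid could open the tertiary alkyl aryl ether and erode C2, or the benzylic cation could lose a proton to give the 2H-chromene.
- The fallback sets out from 17 and separates the two events.
- NaBH4 in MeOH/THF at 0 °C gives 18, this time isolated.
- The benzylic hydroxyl is then removed by ionic hydrogenolysis with Et3SiH and BF3·OEt2 in CH2Cl2 at −78 °C, where the benzylic position ionises but the alkene and the ring ether do not react.
- The fallback comes back at 19. It makes no compound outside the list, F0.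

*Step 5.*
- Risks: Wurtz dimerisation while the β-branched Grignard 10 is formed, or a sluggish coupling.
- The fallback sets out from 4 and 9 and reverses the polarity of both fragments.
- Compound 4 is converted with TsCl/pyridine to (R)-2,6-dimethylhept-6-enyl 4-methylbenzenesulfonate F3.
- Compound 9 is treated with Mg in THF at 0–20 °C, where insertion takes place only at C–Br, to give (S)-6-chloro-3-methylhexylmagnesium bromide F4.
- Li2CuCl4-catalysed coupling of F4 with F3 comes back to the route at 11.

**Further compounds**
F1 | step 8 | (2RS)-6-hydroxy-2,5,7,8-tetramethyl-2-[(4R,8S)-4,8,12-trimethyltridec-12-en-1-yl]chroman-4-one (1:1 epimer mixture) | C=C(C)CCC[C@@H](C)CCC[C@@H](C)CCCC1(C)CC(=O)c2c(C)c(O)c(C)c(C)c2O1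
F2 | step 8 | (2S)-6-hydroxy-2,5,7,8-tetramethyl-2-[(4R,8S)-4,8,12-trimethyltridec-12-en-1-yl]chroman-4-one | C=C(C)CCC[C@@H](C)CCC[C@@H](C)CCC[C@@]1(C)CC(=O)c2c(C)c(O)c(C)c(C)c2O1
F0 | step 9 | none | none
F3 | step 5 | (R)-2,6-dimethylhept-6-enyl 4-methylbenzenesulfonate | C=C(C)CCC[C@@H](C)COS(=O)(=O)c1ccc(C)cc1
F4 | step 5 | (S)-6-chloro-3-methylhexylmagnesium bromide | C[C@@H](CCCCl)CC[Mg]Br
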